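**Retrosynthetic overview**

1. The target is two identical, achiral 7-acetyl-3,6,8-trihydroxy-4,4-dimethylnaphthalen-1(4H)-one halves joined by a CH2 between C2 and C2'; this bridge is cut last, to formaldehyde and the monomer.
2. The strategy rests on ring A of each half: oxygen on C6 and C8 (meta to each other), the acetyl-bearing carbon C7 between them and hydrogen on C5. A vinylketene and a 1-siloxyalkyne deliver exactly this pattern when they are annulated to a phenol.
3. Ring A is therefore disconnected at C7–C8, C5–C6 and C8–C8a into a ring-B diazo ketone (C4a=C8a as the vinyl unit, C4 quaternary) and a siloxyalkyne that carries the acetyl group as a dioxolane.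
4. Ring order: ring B comes preformed from 2,2-dimethylcyclohexane-1,3-dione (enol triflate, methyl enol ether, doubly allylic oxidation, acetyl, diazo transfer); ring A is then closed by the benzannulation. The alkyne comes from ethyl pyruvate by ketalisation and Kowalski homologation.

Key step: step 8

Remark on the chemistry: atom numbers are those of the naphthalen-1(4H)-one half (C1 ketone, C2 bridge carbon, C3 enol carbon, C4 gem-dimethyl carbon, C5 aromatic CH, C6 and C8 hydroxylated carbons, C7 acetyl carbon); the target has no stereocentre and its triketone halves are written as the C3 enols.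

**Route**

Step 1
Reactants: 1 2,2-dimethylcyclohexane-1,3-dione
Product: 2 6,6-dimethyl-5-oxocyclohex-1-en-1-yl trifluoromethanesulfonate
Conditions: KN(SiMe3)2 (1.05 equiv), THF, −78 °C; then PhNTf2, −78 → 0 °C
Reagents that add atoms: N-phenylbis(trifluoromethanesulfonimide), O=S(=O)(N(c1ccccc1)S(=O)(=O)C(F)(F)F)C(F)(F)F
Why: Enol triflate formation, in which one equivalent of hindered amide base should give only the mono-enolate (the carbon between the carbonyl groups is quaternary and a second deprotonation is far slower) and the sulfonimide traps it on oxygen.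

Step 2
Reactants: 2 6,6-dimethyl-5-oxocyclohex-1-en-1-yl trifluoromethanesulfonate
Product: 4 5-methoxy-6,6-dimethylcyclohexa-1,4-dien-1-yl trifluoromethanesulfonate, via dimethyl ketal 3 (not isolated)
Conditions: HC(OMe)3, MeOH, TsOH (cat.), 40 °C; Et3N quench, evaporate; then Me3SiOTf, iPr2NEt, CH2Cl2, −20 °C → rt
Reagents that add atoms: trimethyl orthoformate, COC(OC)OC
Why: Ketalisation followed by silyl triflate/amine-mediated loss of methanol from the ketal (oxocarbenium ion, then deprotonation at the only α-CH2) should give the methyl enol ether regiospecifically, the vinyl triflate being inert to both stages.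

Step 3
Reactants: 4 5-methoxy-6,6-dimethylcyclohexa-1,4-dien-1-yl trifluoromethanesulfonate
Product: 5 5-methoxy-6,6-dimethyl-3-oxocyclohexa-1,4-dien-1-yl trifluoromethanesulfonate
Conditions: t-BuOOH (anhydrous, in decane), pyridinium dichromate (C5H5NH)2Cr2O7 (substoichiometric), Celite, benzene, 10 °C → rt
Reagents that add atoms: tert-butyl hydroperoxide, CC(C)(C)OO
Why: Peroxide oxidation of the doubly allylic CH2 of a 1-methoxycyclohexa-1,4-diene mediated by hexavalent chromium (hydrogen abstraction, capture of the pentadienyl radical at its central carbon, collapse of the mixed peroxide) is an established entry to 3-methoxy-4,4-disubstituted cyclohexa-2,5-dienones, and because the enol ether was fixed in step 2 the methoxy group must end on the carbon next to the quaternary centre.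

Step 4
Reactants: 5 5-methoxy-6,6-dimethyl-3-oxocyclohexa-1,4-dien-1-yl trifluoromethanesulfonate
Product: 7 5-acetyl-3-methoxy-4,4-dimethylcyclohexa-2,5-dien-1-one, via ethoxyvinyl dienone 6 (not isolated)
Conditions: tributyl(1-ethoxyvinyl)stannane, Pd(PPh3)4 (cat.), LiCl, CuI (cat.), THF, 60 °C; then 1 M aq HCl, THF, 0 °C (brief)
Reagents that add atoms: tributyl(1-ethoxyvinyl)stannane, CCCC[Sn](CCCC)(CCCC)C(=C)OCC; water, O
Why: Stille coupling of the β-triflyloxy enone (a vinylogous acyl triflate that adds readily to zerovalent palladium) with the acyl-anion-equivalent stannane, then hydrolysis of the 1-ethoxyvinyl group, which should be much faster than hydrolysis of the hindered vinylogous methyl ester, gives the methyl ketone.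

Step 5
Reactants: 7 5-acetyl-3-methoxy-4,4-dimethylcyclohexa-2,5-dien-1-one
Product: 9 2-diazo-1-(5-methoxy-6,6-dimethyl-3-oxocyclohexa-1,4-dien-1-yl)ethan-1-one, via trifluoroacetyl diketone 8 (not isolated)
Conditions: LiN(SiMe3)2, THF, −78 °C; CF3CO2CH2CF3; then MsN3, Et3N, H2O, MeCN, rt
Reagents that add atoms: methanesulfonyl azide, CS(=O)(=O)N=[N+]=[N-]; 2,2,2-trifluoroethyl trifluoroacetate, O=C(OCC(F)(F)F)C(F)(F)F (its acyl group is carried in 8 only)
Why: Detrifluoroacetylative diazo transfer, in which the acetyl methyl group is the only enolisable position of 7, its lithium enolate is trifluoroacetylated and sulfonyl azide transfer with loss of the trifluoroacetyl group gives the α'-diazo enone without exposing the electron-poor ring alkene to diazomethane.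

Step 6
Reactants: 10 ethyl pyruvate
Product: 11 ethyl 2-methyl-1,3-dioxolane-2-carboxylate
Conditions: HOCH2CH2OH, TsOH (cat.), toluene, reflux, Dean–Stark trap
Reagents that add atoms: ethane-1,2-diol, OCCO
Why: Acid-catalysed ketalisation with azeotropic removal of water masks the ketone that later becomes the C7 acetyl group.

Step 7
Reactants: 11 ethyl 2-methyl-1,3-dioxolane-2-carboxylate; 12 tri(propan-2-yl)silyl trifluoromethanesulfonate
Product: 15 2-methyl-2-{[tri(propan-2-yl)silyl]oxyethynyl}-1,3-dioxolane, via dibromo enolate 13 (not isolated), via lithium ynolate 14 (not isolated)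
Conditions: CH2Br2, lithium 2,2,6,6-tetramethylpiperidide, THF, −78 °C; add 11; LiN(SiMe3)2; n-BuLi, −78 °C → rt; then 12, −78 → 0 °C
Reagents that add atoms: dibromomethane, BrCBr
Why: Kowalski ester homologation, in which dibromomethyllithium adds to the ester, the derived dibromo enolate undergoes bromine–lithium exchange and 1,2-shift of the dioxolanyl carbon to the ynolate, and the bulky silyl triflate then silylates the ynolate on oxygen.

Step 8
Reactants: 9 2-diazo-1-(5-methoxy-6,6-dimethyl-3-oxocyclohexa-1,4-dien-1-yl)ethan-1-one; 15 2-methyl-2-{[tri(propan-2-yl)silyl]oxyethynyl}-1,3-dioxolane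
Product: 19 8-hydroxy-3-methoxy-4,4-dimethyl-7-(2-methyl-1,3-dioxolan-2-yl)-6-[tri(propan-2-yl)silyloxy]naphthalen-1(4H)-one, via vinylketene 16 (not isolated), via vinylcyclobutenone 17 (not isolated), via dienylketene 18 (not isolated)
Conditions: 15 (1.3 equiv), hν (blue LEDs, 440–450 nm), degassed ClCH2CH2Cl, 20 °C, flow reactor, until 9 is consumed; then 80 °C in the dark
Reagents that add atoms: none
Why: Excitation of the diazo ketone expels dinitrogen and the ring-B alkenyl carbon C4a shifts to the carbene carbon (Wolff rearrangement) to give vinylketene 16, whose carbonyl carbon (future C8) bonds to the dioxolanyl-bearing alkyne carbon and whose α-carbon (future C5) bonds to the siloxy-bearing carbon in a (2+2) cycloaddition, forming C7–C8 and C5–C6 in cyclobutenone 17. Four-electron conrotatory opening of 17 gives dienylketene 18, which closes ring A by six-electron disrotatory electrocyclisation between C8 and C8a, and the resulting cyclohexa-2,4-dienone should enolise at once because its C8a hydrogen lies between two carbonyl groups. The closest known reaction type is the Danheiser benzannulation of α'-diazo α,β-enones with siloxyalkynes, run here with visible light as in visible-light Wolff rearrangements. No stereocentre is created, since the sp3 carbons of 17 and of the dienone tautomer are transient. The step needs the regiochemistry that puts oxygen on C6 and the masked acetyl on C7, which the polarisation of the ynol ether secures: its nucleophilic carbon is the one remote from oxygen and it bonds to the electrophilic ketene carbonyl carbon. It also needs the cross-conjugated dienone of ring B to stay out of the photochemistry, which is secured by irradiating only in the long-wavelength diazo carbonyl band, by finishing the cyclobutenone-to-phenol stage thermally in the dark, and by quaternary C4, which prevents ring B from aromatising.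

Step 9
Reactants: 19 8-hydroxy-3-methoxy-4,4-dimethyl-7-(2-methyl-1,3-dioxolan-2-yl)-6-[tri(propan-2-yl)silyloxy]naphthalen-1(4H)-one
Product: 21 7-acetyl-3,6,8-trihydroxy-4,4-dimethylnaphthalen-1(4H)-one, via diphenol 20 (not isolated)
Conditions: Bu4NF, THF, 0 °C; then 3 M aq HCl, THF, 50 °C
Reagents that add atoms: water, O
Why: Fluoride cleavage of the aryl silyl ether followed by acid hydrolysis of the dioxolane (to the C7 acetyl group) and of the vinylogous methyl ester (to the C1/C3 β-diketone, written as its C3 enol) are standard deprotections that the hydrogen-bonded acylresorcinol core should tolerate.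

Step 10
Reactants: 21 7-acetyl-3,6,8-trihydroxy-4,4-dimethylnaphthalen-1(4H)-one (2 equiv); 22 formaldehyde
Product: 24 2,2'-methylenebis[7-acetyl-3,6,8-trihydroxy-4,4-dimethylnaphthalen-1(4H)-one] (target CNP0295164.0), via methylidene trione 23 (not isolated)
Conditions: 37% aq HCHO (0.5 equiv), NaOAc/AcOH buffer (pH about 5), EtOH–H2O, rt
Reagents that add atoms: none
Why: Knoevenagel condensation of the cyclic β-diketone carbon C2 with formaldehyde and Michael addition of a second molecule of 21 to the methylidene trione (the dimedone–formaldehyde reaction) should form the bridge, because at pH 5 only the β-diketone is ionised and the aromatic C5–H, shielded by the peri gem-dimethyl group, does not compete.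

**Compound list**

1 | 2,2-dimethylcyclohexane-1,3-dione | CC1(C)C(=O)CCCC1=O | starting material
2 | 6,6-dimethyl-5-oxocyclohex-1-en-1-yl trifluoromethanesulfonate | CC1(C)C(=O)CCC=C1OS(=O)(=O)C(F)(F)F | intermediate
3 | 5,5-dimethoxy-6,6-dimethylcyclohex-1-en-1-yl trifluoromethanesulfonate | COC1(OC)CCC=C(OS(=O)(=O)C(F)(F)F)C1(C)C | intermediate (not isolated)
4 | 5-methoxy-6,6-dimethylcyclohexa-1,4-dien-1-yl trifluoromethanesulfonate | COC1=CCC=C(OS(=O)(=O)C(F)(F)F)C1(C)C | intermediate
5 | 5-methoxy-6,6-dimethyl-3-oxocyclohexa-1,4-dien-1-yl trifluoromethanesulfonate | COC1=CC(=O)C=C(OS(=O)(=O)C(F)(F)F)C1(C)C | intermediate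
6 | 5-(1-ethoxyethenyl)-3-methoxy-4,4-dimethylcyclohexa-2,5-dien-1-one | CCOC(=C)C1=CC(=O)C=C(OC)C1(C)C | intermediate (not isolated)
7 | 5-acetyl-3-methoxy-4,4-dimethylcyclohexa-2,5-dien-1-one | CC(=O)C1=CC(=O)C=C(OC)C1(C)C | intermediate
8 | 4,4,4-trifluoro-1-(5-methoxy-6,6-dimethyl-3-oxocyclohexa-1,4-dien-1-yl)butane-1,3-dione | COC1=CC(=O)C=C(C(=O)CC(=O)C(F)(F)F)C1(C)C | intermediate (not isolated)
9 | 2-diazo-1-(5-methoxy-6,6-dimethyl-3-oxocyclohexa-1,4-dien-1-yl)ethan-1-one | COC1=CC(=O)C=C(C(=O)C=[N+]=[N-])C1(C)C | intermediate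
10 | ethyl pyruvate | CCOC(=O)C(C)=O | starting material
11 | ethyl 2-methyl-1,3-dioxolane-2-carboxylate | CCOC(=O)C1(C)OCCO1 | intermediate
12 | tri(propan-2-yl)silyl trifluoromethanesulfonate | CC(C)[Si](OS(=O)(=O)C(F)(F)F)(C(C)C)C(C)C | starting material
13 | lithium 2,2-dibromo-1-(2-methyl-1,3-dioxolan-2-yl)ethen-1-olate | [Li]OC(=C(Br)Br)C1(C)OCCO1 | intermediate (not isolated)
14 | lithium 2-(2-methyl-1,3-dioxolan-2-yl)ethyn-1-olate | [Li]OC#CC1(C)OCCO1 | intermediate (not isolated)
15 | 2-methyl-2-{[tri(propan-2-yl)silyl]oxyethynyl}-1,3-dioxolane | CC1(OCCO1)C#CO[Si](C(C)C)(C(C)C)C(C)C | intermediate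
16 | 3-methoxy-4,4-dimethyl-5-(2-oxoethenyl)cyclohexa-2,5-dien-1-one (vinylketene) | COC1=CC(=O)C=C(C=C=O)C1(C)C | intermediate (not isolated)
17 | 4-(5-methoxy-6,6-dimethyl-3-oxocyclohexa-1,4-dien-1-yl)-2-(2-methyl-1,3-dioxolan-2-yl)-3-[tri(propan-2-yl)silyloxy]cyclobut-2-en-1-one (racemic, transient) | COC1=CC(=O)C=C(C2C(=O)C(C3(C)OCCO3)=C2O[Si](C(C)C)(C(C)C)C(C)C)C1(C)C | intermediate (not isolated)
18 | (3E)-4-(5-methoxy-6,6-dimethyl-3-oxocyclohexa-1,4-dien-1-yl)-2-(2-methyl-1,3-dioxolan-2-yl)-3-[tri(propan-2-yl)silyloxy]buta-1,3-dien-1-one (ketene carbon cis to ring B) | O=C=C(C1(C)OCCO1)/C(O[Si](C(C)C)(C(C)C)C(C)C)=C\C1=CC(=O)C=C(OC)C1(C)C | intermediate (not isolated)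
19 | 8-hydroxy-3-methoxy-4,4-dimethyl-7-(2-methyl-1,3-dioxolan-2-yl)-6-[tri(propan-2-yl)silyloxy]naphthalen-1(4H)-one | COC1=CC(=O)c2c(O)c(C3(C)OCCO3)c(O[Si](C(C)C)(C(C)C)C(C)C)cc2C1(C)C | intermediate
20 | 6,8-dihydroxy-3-methoxy-4,4-dimethyl-7-(2-methyl-1,3-dioxolan-2-yl)naphthalen-1(4H)-one | COC1=CC(=O)c2c(O)c(C3(C)OCCO3)c(O)cc2C1(C)C | intermediate (not isolated)
21 | 7-acetyl-3,6,8-trihydroxy-4,4-dimethylnaphthalen-1(4H)-one | CC(=O)c1c(O)cc2c(c1O)C(=O)C=C(O)C2(C)C | intermediate
22 | formaldehyde | C=O | starting material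
23 | 7-acetyl-6,8-dihydroxy-4,4-dimethyl-2-methylidenenaphthalene-1,3(2H,4H)-dione | CC(=O)c1c(O)cc2c(c1O)C(=O)C(=C)C(=O)C2(C)C | intermediate (not isolated)
24 | 2,2'-methylenebis[7-acetyl-3,6,8-trihydroxy-4,4-dimethylnaphthalen-1(4H)-one] (CNP0295164.0) | CC(=O)c1c(O)cc2c(c1O)C(=O)C(CC1=C(O)C(C)(C)c3cc(O)c(C(C)=O)c(O)c3C1=O)=C(O)C2(C)C | target

**Step count**

Total: 10 steps. Longest linear sequence: 8 steps (steps 1, 2, 3, 4, 5, 8, 9, 10); the alkyne branch is 2 steps (6, 7).

**Steps most likely to fail, with fallbacks**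

Step 8. Excitation may leak into the cross-conjugated dienone of ring B and cause its photorearrangement, or the vinylketene may be captured too slowly by the hindered ynol ether and dimerise. The fallback takes ring B through the annulation without the C1 carbonyl and oxidises afterwards. It sets out from 4. Carbonylative Stille coupling (CO, SnMe4, Pd(PPh3)4, LiCl, THF, 55 °C) should give 1-(5-methoxy-6,6-dimethylcyclohexa-1,4-dien-1-yl)ethan-1-one F1. Diazo transfer as in step 5 should give 2-diazo-1-(5-methoxy-6,6-dimethylcyclohexa-1,4-dien-1-yl)ethan-1-one F2, an ordinary cyclohexenyl diazo ketone with no dienone chromophore. Benzannulation of F2 with 15 (irradiation, then 80 °C) should give 6-methoxy-5,5-dimethyl-2-(2-methyl-1,3-dioxolan-2-yl)-3-[tri(propan-2-yl)silyloxy]-5,8-dihydronaphthalen-1-ol F3. Silylation of the phenol (t-BuMe2SiOTf, 2,6-lutidine) gives the silyl ether tert-butyl({6-methoxy-5,5-dimethyl-2-(2-methyl-1,3-dioxolan-2-yl)-3-[tri(propan-2-yl)silyloxy]-5,8-dihydronaphthalen-1-yl}oxy)dimethylsilane F4. Its CH2 is benzylic and allylic to the enol ether, and oxidation under the conditions of step 3 should give 8-{[tert-butyl(dimethyl)silyl]oxy}-3-methoxy-4,4-dimethyl-7-(2-methyl-1,3-dioxolan-2-yl)-6-[tri(propan-2-yl)silyloxy]naphthalen-1(4H)-one F5. Bu4NF removes both silyl groups and the route is rejoined at 20, which the acid stage of step 9 converts into 21.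

Step 3. The methyl enol ether may be hydrolysed or oxidatively cleaved before the doubly allylic hydrogen is abstracted, or the dienone may be over-oxidised. The fallback oxidises a substrate without an enol ether and brings in the methoxy group afterwards. It sets out from 2. A second enol triflation (KN(SiMe3)2, PhNTf2, THF, −78 °C) should give the symmetric 6,6-dimethylcyclohexa-1,4-diene-1,5-diyl bis(trifluoromethanesulfonate) F6. The same peroxide oxidation should give 6,6-dimethyl-3-oxocyclohexa-1,4-diene-1,5-diyl bis(trifluoromethanesulfonate) F7. One equivalent of NaOMe (MeOH/THF, −40 °C) replaces one triflate by addition–elimination; the vinylogous ester formed is less electrophilic, so a second substitution should be slower. The route is rejoined at 5.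

Step 7. The 1,2-shift of the electron-poor tertiary dioxolanyl carbon in the carbenoid enolate may be slow, so that the carbenoid decomposes during the warming the rearrangement needs. The fallback reaches the ynolate by oxidation of an acetylide instead of by rearrangement. It sets out from 11. Reduction (i-Bu2AlH, CH2Cl2, −78 °C) should give 2-methyl-1,3-dioxolane-2-carbaldehyde F8. Homologation with the Ohira–Bestmann reagent (K2CO3, MeOH) should give 2-ethynyl-2-methyl-1,3-dioxolane F9. Deprotonation (n-BuLi, THF, −78 °C) gives lithium (2-methyl-1,3-dioxolan-2-yl)acetylide F10, which t-BuOOLi should oxidise to ynolate 14 at −78 → 0 °C. Silylation with 12 rejoins the route at 15.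

**Further compounds**

F1 | step 8 | 1-(5-methoxy-6,6-dimethylcyclohexa-1,4-dien-1-yl)ethan-1-one | CC(=O)C1=CCC=C(OC)C1(C)C
F2 | step 8 | 2-diazo-1-(5-methoxy-6,6-dimethylcyclohexa-1,4-dien-1-yl)ethan-1-one | COC1=CCC=C(C(=O)C=[N+]=[N-])C1(C)C
F3 | step 8 | 6-methoxy-5,5-dimethyl-2-(2-methyl-1,3-dioxolan-2-yl)-3-[tri(propan-2-yl)silyloxy]-5,8-dihydronaphthalen-1-ol | COC1=CCc2c(O)c(C3(C)OCCO3)c(O[Si](C(C)C)(C(C)C)C(C)C)cc2C1(C)C
F4 | step 8 | tert-butyl({6-methoxy-5,5-dimethyl-2-(2-methyl-1,3-dioxolan-2-yl)-3-[tri(propan-2-yl)silyloxy]-5,8-dihydronaphthalen-1-yl}oxy)dimethylsilane | COC1=CCc2c(O[Si](C)(C)C(C)(C)C)c(C3(C)OCCO3)c(O[Si](C(C)C)(C(C)C)C(C)C)cc2C1(C)C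
F5 | step 8 | 8-{[tert-butyl(dimethyl)silyl]oxy}-3-methoxy-4,4-dimethyl-7-(2-methyl-1,3-dioxolan-2-yl)-6-[tri(propan-2-yl)silyloxy]naphthalen-1(4H)-one | COC1=CC(=O)c2c(O[Si](C)(C)C(C)(C)C)c(C3(C)OCCO3)c(O[Si](C(C)C)(C(C)C)C(C)C)cc2C1(C)C
F6 | step 3 | 6,6-dimethylcyclohexa-1,4-diene-1,5-diyl bis(trifluoromethanesulfonate) | CC1(C)C(OS(=O)(=O)C(F)(F)F)=CCC=C1OS(=O)(=O)C(F)(F)F
F7 | step 3 | 6,6-dimethyl-3-oxocyclohexa-1,4-diene-1,5-diyl bis(trifluoromethanesulfonate) | CC1(C)C(OS(=O)(=O)C(F)(F)F)=CC(=O)C=C1OS(=O)(=O)C(F)(F)F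
F8 | step 7 | 2-methyl-1,3-dioxolane-2-carbaldehyde | CC1(C=O)OCCO1
F9 | step 7 | 2-ethynyl-2-methyl-1,3-dioxolane | C#CC1(C)OCCO1
F10 | step 7 | lithium (2-methyl-1,3-dioxolan-2-yl)acetylide | [Li]C#CC1(C)OCCO1
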